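The 1,4-dioxane ring is opened at the O1–C8a bond. In ring A, O4 on C4a lies between O1 (C8a) and the 5-OH (C5) and para to C7. C5 and C8a are therefore equivalent in a 2,6-dibromo-4-(dioxolanyl)phenyl ether. One copper-catalysed intramolecular etherification joins the benzylic C2 hydroxyl to either bromide carbon. It closes the ring, carries the threo C2/C3 pair (set by an Evans syn glycolate aldol) unchanged into the trans ring, and leaves the second bromine at C5 as the latent phenol. The precursor is the (1S,2S)-1-aryl-2-aryloxypropane-1,3-diol whose primary hydroxyl is tritylated and whose C7 aldehyde is masked as a dioxolane.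

Key step: step 6

Remarks
- Positions follow 2,3-dihydro-1,4-benzodioxine numbering: ring B sits on C2, the hydroxymethyl group on C3, and ring A spans C4a–C8a. The target is (2S,3S), trans.
- Assumption: (R)-4-benzyl-3-(chloroacetyl)oxazolidin-2-one is taken to be a purchasable chiral building block.
- The primary hydroxyl is carried as a trityl ether. A silyl group could migrate to the benzylic alkoxide under hot carbonate and free the more reactive primary oxygen, which would close the isomeric six-membered ring. Trityl cannot migrate, survives hot aqueous KOH in step 7, and leaves together with the acetal in one acid step.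
- The phenol is alkylated before acetalisation, so no acetal ever sits para to a free phenol.
- Both stereocentres come from one auxiliary-controlled aldol, so the threo relation does not depend on a substitution at an electron-rich benzylic carbon.

Step 1
Reactants: 1 3,5-dibromo-4-hydroxybenzaldehyde; 2 (R)-4-benzyl-3-(chloroacetyl)oxazolidin-2-one
Product: 4 (R)-4-benzyl-3-[2-(2,6-dibromo-4-formylphenoxy)acetyl]oxazolidin-2-one, via iodoacetyl imide 3 (not isolated)
Conditions: K2CO3 (1.5 equiv), KI (20 mol %), MeCN, 45 °C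
Reagents that add atoms: none
Why: Williamson ether synthesis at an activated α-halo carbonyl carbon, relayed by Finkelstein exchange to 3; the phenoxide of 1 is so weakly basic that acyl attack on the imide is reversible and unproductive, leaving SN2 displacement as the only outlet.

Step 2
Reactants: 4 (R)-4-benzyl-3-[2-(2,6-dibromo-4-formylphenoxy)acetyl]oxazolidin-2-one
Product: 5 (R)-4-benzyl-3-{2-[2,6-dibromo-4-(1,3-dioxolan-2-yl)phenoxy]acetyl}oxazolidin-2-one
Conditions: TMSOCH2CH2OTMS (1.5 equiv), TMSOTf (5 mol %), CH2Cl2, −78 to −20 °C; pyridine quench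
Reagents that add atoms: 1,2-bis(trimethylsilyloxy)ethane, C[Si](C)(C)OCCO[Si](C)(C)C
Why: Noyori acetalisation, in which catalytic TMSOTf activates the aldehyde towards the bis-silyl glycol ether under aprotic low-temperature conditions that leave the N-acyl oxazolidinone intact, with formation of the Si–O–Si bond as driving force.

Step 3
Reactants: 5 (R)-4-benzyl-3-{2-[2,6-dibromo-4-(1,3-dioxolan-2-yl)phenoxy]acetyl}oxazolidin-2-one; 6 3,4,5-trimethoxybenzaldehyde
Product: 9 (R)-4-benzyl-3-{(2R,3S)-2-[2,6-dibromo-4-(1,3-dioxolan-2-yl)phenoxy]-3-hydroxy-3-(3,4,5-trimethoxyphenyl)propanoyl}oxazolidin-2-one (syn aldol), via boron enolate 7 (not isolated), via boron aldolate 8 (not isolated)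
Conditions: Bu2BOTf (1.1 equiv), Et3N (1.3 equiv), CH2Cl2, −78 to 0 °C; 6, −78 to 0 °C; pH 7 buffer, MeOH, 30% H2O2, 0 °C
Reagents that add atoms: none
Why: Evans syn glycolate aldol, in which soft enolisation gives the (Z)-boron enolate 7, which adds to 6 through a chair Zimmerman–Traxler transition state on the face remote from the benzyl group of the (R)-auxiliary; this sets the syn (2R,3S) pair (future ring carbons C3 and C2) in one operation, and the acetal, deactivated by two meta bromines, should tolerate the slight excess of boron Lewis acid.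

Step 4
Reactants: 9 syn aldol adduct
Product: 10 (1S,2S)-2-[2,6-dibromo-4-(1,3-dioxolan-2-yl)phenoxy]-1-(3,4,5-trimethoxyphenyl)propane-1,3-diol (threo)
Conditions: NaBH4 (4 equiv), THF/H2O (3:1), 0 °C to rt
Reagents that add atoms: none
Why: Reductive removal of the Evans auxiliary, in which borohydride attacks the more electrophilic exocyclic imide carbonyl and takes it to the primary alcohol; aryl bromides and acetal are inert and the low temperature guards against retro-aldol cleavage, so both stereocentres are kept (the aryloxy carbon changes from R to S only because the priorities change).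

Step 5
Reactants: 10 threo diol
Product: 11 (1S,2S)-2-[2,6-dibromo-4-(1,3-dioxolan-2-yl)phenoxy]-1-(3,4,5-trimethoxyphenyl)-3-(trityloxy)propan-1-ol
Conditions: TrCl (1.2 equiv), Et3N (2 equiv), DMAP (10 mol %), CH2Cl2, rt
Reagents that add atoms: trityl chloride, ClC(c1ccccc1)(c1ccccc1)c1ccccc1
Why: Tritylation (SN1-type transfer of the trityl cation, DMAP-assisted) is governed by steric demand and should take only the primary hydroxyl, leaving the hindered benzylic hydroxyl free for ring closure.

Step 6
Reactants: 11 (1S,2S)-2-[2,6-dibromo-4-(1,3-dioxolan-2-yl)phenoxy]-1-(3,4,5-trimethoxyphenyl)-3-(trityloxy)propan-1-ol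
Product: 12 (2S,3S)-5-bromo-7-(1,3-dioxolan-2-yl)-2-(3,4,5-trimethoxyphenyl)-3-(trityloxymethyl)-2,3-dihydro-1,4-benzodioxine (trans)
Conditions: CuI (10 mol %), 1,10-phenanthroline (20 mol %), Cs2CO3 (2 equiv), toluene (0.05 M), 100 °C, under argon
Reagents that add atoms: none
Why: Cs2CO3 generates the benzylic C2 alkoxide, which binds phenanthroline-ligated monovalent copper; oxidative addition of a neighbouring C–Br bond gives a seven-membered trivalent-copper metallacycle (Cu, O1, C2, C3, O4, C4a, C8a), and C–O reductive elimination forms O1–C8a. The closest known reaction type is the intramolecular Ullmann-type etherification of aryl bromides by secondary alcohols, an established entry to 2,3-dihydro-1,4-benzodioxines. The six-membered dioxane ring closes in a 6-exo manner, the departing bromide lying outside the new ring and O4–C4a serving as the tether. No stereocentre is created and no bond to C2 or C3 is broken, so the (1S,2S)-threo pair of 11 becomes the (2S,3S)-trans ring with both large groups equatorial. No site selectivity is required, because rotation about the O4–C4a bond interchanges the two bromines and both closures give the same 12; the chemoselectivity that is required (secondary versus primary oxygen) is secured by the trityl ether, which cannot migrate to the alkoxide as a silyl group might. The dioxolane keeps ring A free of a para acceptor and so disfavours Smiles-type ipso attack at C4a, while intramolecularity lets the first coupling outrun any intermolecular reaction of the surviving C5 bromide.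

Step 7
Reactants: 12 trans 5-bromobenzodioxane
Product: 13 (2S,3S)-7-(1,3-dioxolan-2-yl)-2-(3,4,5-trimethoxyphenyl)-3-(trityloxymethyl)-2,3-dihydro-1,4-benzodioxin-5-ol
Conditions: Pd2(dba)3 (2 mol %), tBuBrettPhos (8 mol %), KOH (4 equiv), 1,4-dioxane/H2O (1:1), 90 °C, under argon; aq NaH2PO4
Reagents that add atoms: potassium hydroxide, [K+].[OH-]
Why: Palladium-catalysed hydroxylation of an aryl bromide (Buchwald–Hartwig-type C–O coupling), in which zerovalent palladium carrying the bulky biaryl phosphine inserts into the C5–Br bond, hydroxide replaces bromide and C–O reductive elimination releases the phenoxide, while trityl ether, dioxolane and both ring ethers are inert to hot aqueous KOH.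

Step 8
Reactants: 13 protected 5-phenol
Product: 14 (2S,3S)-5-hydroxy-3-(hydroxymethyl)-2-(3,4,5-trimethoxyphenyl)-2,3-dihydro-1,4-benzodioxine-7-carbaldehyde
Conditions: 2 M aq HCl/THF (1:3), 40 °C
Reagents that add atoms: water, O
Why: Acid-catalysed hydrolysis, in which the dioxolane opens through its oxocarbenium ion and the trityl ether through the trityl cation, both trapped by water, whereas the aryl alkyl ethers of the dioxane ring and the two stereocentres should be untouched under these mild conditions.

Step 9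
Reactants: 14 hydroxy aldehyde
Product: 15 (E)-3-[(2S,3S)-5-hydroxy-3-(hydroxymethyl)-2-(3,4,5-trimethoxyphenyl)-2,3-dihydro-1,4-benzodioxin-7-yl]prop-2-enal (CNP0241953.1)
Conditions: Ph3P=CHCHO (1.2 equiv), toluene/1,4-dioxane (1:1), 80 °C
Reagents that add atoms: (triphenylphosphoranylidene)acetaldehyde, O=CC=P(c1ccccc1)(c1ccccc1)c1ccccc1
Why: Wittig olefination with a stabilised, non-basic ylide tolerates the primary alcohol and the free phenol (meta to the aldehyde, so it does not deactivate it) and passes through the trans-oxaphosphetane to the (E)-enal, a small excess of ylide limiting a second homologation.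

Compound list
1 | 3,5-dibromo-4-hydroxybenzaldehyde | O=Cc1cc(Br)c(O)c(Br)c1 | starting material
2 | (R)-4-benzyl-3-(chloroacetyl)oxazolidin-2-one | O=C(CCl)N1[C@H](Cc2ccccc2)COC1=O | starting material
3 | (R)-4-benzyl-3-(iodoacetyl)oxazolidin-2-one | O=C(CI)N1[C@H](Cc2ccccc2)COC1=O | intermediate
4 | (R)-4-benzyl-3-[2-(2,6-dibromo-4-formylphenoxy)acetyl]oxazolidin-2-one | O=Cc1cc(Br)c(OCC(=O)N2[C@H](Cc3ccccc3)COC2=O)c(Br)c1 | intermediate
5 | (R)-4-benzyl-3-{2-[2,6-dibromo-4-(1,3-dioxolan-2-yl)phenoxy]acetyl}oxazolidin-2-one | O=C(COc1c(Br)cc(C2OCCO2)cc1Br)N3[C@H](Cc4ccccc4)COC3=O | intermediate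
6 | 3,4,5-trimethoxybenzaldehyde | COc1cc(C=O)cc(OC)c1OC | starting material
7 | (Z)-dibutylboron enolate of 5 | CCCCB(CCCC)O/C(=C\Oc1c(Br)cc(C2OCCO2)cc1Br)N3[C@H](Cc4ccccc4)COC3=O | intermediate
8 | dibutylboron aldolate of 9 | COc1cc([C@H](OB(CCCC)CCCC)[C@H](C(=O)N2[C@H](Cc3ccccc3)COC2=O)Oc4c(Br)cc(C5OCCO5)cc4Br)cc(OC)c1OC | intermediate
9 | (R)-4-benzyl-3-{(2R,3S)-2-[2,6-dibromo-4-(1,3-dioxolan-2-yl)phenoxy]-3-hydroxy-3-(3,4,5-trimethoxyphenyl)propanoyl}oxazolidin-2-one | COc1cc([C@H](O)[C@H](C(=O)N2[C@H](Cc3ccccc3)COC2=O)Oc4c(Br)cc(C5OCCO5)cc4Br)cc(OC)c1OC | intermediate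
10 | (1S,2S)-2-[2,6-dibromo-4-(1,3-dioxolan-2-yl)phenoxy]-1-(3,4,5-trimethoxyphenyl)propane-1,3-diol | COc1cc([C@H](O)[C@H](CO)Oc2c(Br)cc(C3OCCO3)cc2Br)cc(OC)c1OC | intermediate
11 | (1S,2S)-2-[2,6-dibromo-4-(1,3-dioxolan-2-yl)phenoxy]-1-(3,4,5-trimethoxyphenyl)-3-(trityloxy)propan-1-ol | COc1cc([C@H](O)[C@H](COC(c2ccccc2)(c3ccccc3)c4ccccc4)Oc5c(Br)cc(C6OCCO6)cc5Br)cc(OC)c1OC | intermediate
12 | (2S,3S)-5-bromo-7-(1,3-dioxolan-2-yl)-2-(3,4,5-trimethoxyphenyl)-3-(trityloxymethyl)-2,3-dihydro-1,4-benzodioxine | COc1cc([C@@H]2Oc3cc(C4OCCO4)cc(Br)c3O[C@H]2COC(c5ccccc5)(c6ccccc6)c7ccccc7)cc(OC)c1OC | intermediate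
13 | (2S,3S)-7-(1,3-dioxolan-2-yl)-2-(3,4,5-trimethoxyphenyl)-3-(trityloxymethyl)-2,3-dihydro-1,4-benzodioxin-5-ol | COc1cc([C@@H]2Oc3cc(C4OCCO4)cc(O)c3O[C@H]2COC(c5ccccc5)(c6ccccc6)c7ccccc7)cc(OC)c1OC | intermediate
14 | (2S,3S)-5-hydroxy-3-(hydroxymethyl)-2-(3,4,5-trimethoxyphenyl)-2,3-dihydro-1,4-benzodioxine-7-carbaldehyde | COc1cc([C@@H]2Oc3cc(C=O)cc(O)c3O[C@H]2CO)cc(OC)c1OC | intermediate
15 | (E)-3-[(2S,3S)-5-hydroxy-3-(hydroxymethyl)-2-(3,4,5-trimethoxyphenyl)-2,3-dihydro-1,4-benzodioxin-7-yl]prop-2-enal | COc1cc([C@@H]2Oc3cc(/C=C/C=O)cc(O)c3O[C@H]2CO)cc(OC)c1OC | target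

Total step count: 9. Longest linear sequence: 9 steps (1 to 15; 2 enters at step 1 and 6 at step 3).

Steps most likely to fail

1. Step 6 (ring closure). Copper may insert only slowly into the crowded C–Br bond. The hot carbonate could then drive expulsion of the aryloxide by the neighbouring alkoxide, hydrodebromination, or oxidation of the benzylic alcohol. The fallback changes the electrophile before closing the ring. From 11, a base-free copper-catalysed aromatic halogen exchange (CuI, trans-N,N'-dimethylcyclohexane-1,2-diamine, NaI, 1,4-dioxane, 110 °C) should give the diiodo alcohol F1. Its weaker C–I bonds should allow the same etherification at 25–50 °C (CuI, 1,10-phenanthroline, Cs2CO3, MeCN) to give the trans 5-iodobenzodioxane F2. Hydroxylation of the iodide under the step 7 conditions rejoins the route at 13. Any mixed bromo-iodo material should close at the iodide and converge on 13 as well.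

2. Step 9 (two-carbon homologation). The electron-rich aldehyde may react sluggishly, and the product enal may undergo a second olefination. The fallback builds the enal through the ester oxidation level. From 14, the ester ylide Ph3P=CHCO2Et (THF, 50 °C), whose product cannot react again, should give the ethyl (E)-acrylate F3. Excess iBu2AlH (CH2Cl2/THF, −78 °C) should reduce it to the (E)-allylic alcohol F4. MnO2 (CH2Cl2/acetone, rt) should oxidise only the allylic hydroxyl, arriving at 15.

3. Step 7 (bromide to phenol). The C–Br bond may be reduced, or the product phenoxide may be arylated by unreacted bromide. The fallback goes through a carbon–boron bond. From 12, Miyaura borylation (Pd(dppf)Cl2, B2pin2, KOAc, 1,4-dioxane, 90 °C) should give the 5-pinacolboronate F5. Oxidation with H2O2/NaOH (THF, 0 °C) returns to 13.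

Further compounds
F1 | step 6 | (1S,2S)-2-[2,6-diiodo-4-(1,3-dioxolan-2-yl)phenoxy]-1-(3,4,5-trimethoxyphenyl)-3-(trityloxy)propan-1-ol | COc1cc([C@H](O)[C@H](COC(c2ccccc2)(c3ccccc3)c4ccccc4)Oc5c(I)cc(C6OCCO6)cc5I)cc(OC)c1OC
F2 | step 6 | (2S,3S)-5-iodo-7-(1,3-dioxolan-2-yl)-2-(3,4,5-trimethoxyphenyl)-3-(trityloxymethyl)-2,3-dihydro-1,4-benzodioxine | COc1cc([C@@H]2Oc3cc(C4OCCO4)cc(I)c3O[C@H]2COC(c5ccccc5)(c6ccccc6)c7ccccc7)cc(OC)c1OC
F3 | step 9 | ethyl (E)-3-[(2S,3S)-5-hydroxy-3-(hydroxymethyl)-2-(3,4,5-trimethoxyphenyl)-2,3-dihydro-1,4-benzodioxin-7-yl]prop-2-enoate | COc1cc([C@@H]2Oc3cc(/C=C/C(=O)OCC)cc(O)c3O[C@H]2CO)cc(OC)c1OC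
F4 | step 9 | (2S,3S)-3-(hydroxymethyl)-7-[(E)-3-hydroxyprop-1-enyl]-2-(3,4,5-trimethoxyphenyl)-2,3-dihydro-1,4-benzodioxin-5-ol | COc1cc([C@@H]2Oc3cc(/C=C/CO)cc(O)c3O[C@H]2CO)cc(OC)c1OC
F5 | step 7 | (2S,3S)-7-(1,3-dioxolan-2-yl)-5-(4,4,5,5-tetramethyl-1,3,2-dioxaborolan-2-yl)-2-(3,4,5-trimethoxyphenyl)-3-(trityloxymethyl)-2,3-dihydro-1,4-benzodioxine | COc1cc([C@@H]2Oc3cc(C4OCCO4)cc(B5OC(C)(C)C(C)(C)O5)c3O[C@H]2COC(c6ccccc6)(c7ccccc7)c8ccccc8)cc(OC)c1OC
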